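(All constants were drawn at random within sensible limits; the run is a simulation.)

At early times L stands near its charge, so the meeting began with the first minutes of three flasks, dawn, summer and spring, which differ in the L charged.

| flask | E | L | time |
|---|---|---|---|
| dawn | 0.80 M | 2.20 equiv | 25 min |
| summer | 0.80 M | 1.00 equiv | 25 min |
| spring | 0.80 M | 1.50 equiv | 25 min |

    E + L → J + Z (k1 = 7.9 × 10⁻⁴ M⁻¹ s⁻¹)
    Z + L ⇌ J + G (K2 = 2.1, k2 = 5.0 × 10⁻⁴ M⁻¹ s⁻¹)
    L ⇌ Q (K3 = 1.4, k3 = 1.3 × 10⁻⁴ s⁻¹)
    E + Z ⇌ E.Z, settled at all times (K4 = 2.5 M⁻¹)

- percent here means E units held: one E.Z counts as two
- what is said of Z includes E.Z
- in an amount of Z, one E.Z counts as one Z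
- run time (dawn): 25 min

- which of these there is most of at the end, counted by the E in it, dawn (G / Z / E)
- which of these there is most of at the end, counted by the E in it, summer (G / Z / E)
- which of these there is most of at the end, counted by the E in it, spring (G / Z / E)
- final amount of the leader among these, as a percentage of the E charged, in dawn
- final amount of the leader among these, as a percentage of the E charged, in summer
- final amount of the leader among these, as a percentage of the E charged, in spring

The kineticist argued at the board that E is lost at the first step's rate constant times E times L. While L stays near its charge, she said, this is a pseudo-first-order decay of E. She therefore proposed one quantity, the exchange half-life: ln(2) over the rate constant times the concentration of L as charged, for summer 18.3 min. It comes to 8.31 min for dawn and 12.2 min for spring.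

She granted that L falls, being spent by both exchanges, and noted that its forward drain into Q, taken alone, has a half-life of 89 min, slower than the summer exchange. Over 25 min her reckoning left E at 12.4% in dawn, 38.8% in summer and 24.1% in spring. Summer's E was the highest of these, but it was still below the part exchanged, so she named Z the leader in each flask. She gave no figure for Z, since her reckoning stopped before the second exchange and E.Z.

The forecast's author then reported Z leading at 61% in dawn, 53% in summer and 59% in spring, on the grounds that “little G forms and the Z pool leads in all three runs”. The two agreed on the leader, but her figures were for E and the forecast's for Z.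

The simulation gives Z the lead in dawn at 47.8% and in spring at 44.1%. In summer, though, E leads at 42.5%, with Z at 36.7%.

Dawn's E ends at 20.9% and, without the difference in equivalents of L, at 42.5%, so that difference is the main reason for the gap of 22 percentage points; the exchange half-life is 8.31 min in dawn, shorter than summer's 18.3 min. For the neighbour of dawn charged with 0.550 equiv of L, the exchange half-life is 33.2 min, longer than the 25 min allowed, so the reckoning leaves 59.3% of E. That neighbour ends with E in the lead at 60.7%.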